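**Retrosynthetic overview**
1. 30 ⇐ 26: phenol deacetylation, convex-face epoxidation of C8=C9 and acylation of the 6-OH come last.
2. 26 ⇐ 22: the seven-membered ring is closed second, by RCM at C8=C9; the C6 carbinol is then reset by oxidation and chelation-controlled reduction.
3. 22 ⇐ 13: the C4 carbinol comes from i-PrCeCl2 addition after a Wharton transposition (C2=O → C4–O); the C6–C7 bond comes from methallylboration.
4. 13 ⇐ 9: quaternary C1 is built by allylation, then methylation anti to the C5 arm of a 4-substituted cyclopentenone.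
5. 9 ⇐ 3: the five-membered ring is closed first, by RCM; C5 comes from Johnson–Claisen chirality transfer from carbinol 4, made by ketoreductase reduction of achiral enone 3.

Assumption and notation: 1, 2, 27, 2-methylallyl-B(pin) and a ketoreductase screening panel are taken as commercial; C1–C10 are daucane locants (C1 angular-methyl carbon, C4 isopropyl carbinol, C5 ring-fusion CH, C6 ester carbon, C8/C9 epoxide carbons) and β is the face of the angular methyl.

**Step 1**
Reactants: 1 2-((tert-butyldimethylsilyl)oxy)acetaldehyde; 2 1-(triphenyl-λ5-phosphanylidene)propan-2-one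
Product: 3 (E)-5-((tert-butyldimethylsilyl)oxy)pent-3-en-2-one
Conditions: CH2Cl2, rt, 16 h
Reagents that add atoms: none
Why: Wittig olefination with a carbonyl-stabilised ylide gives the (E)-enone selectively and creates no stereocentre.

**Step 2**
Reactants: 3 (E)-5-((tert-butyldimethylsilyl)oxy)pent-3-en-2-one
Product: 4 (R,E)-5-((tert-butyldimethylsilyl)oxy)pent-3-en-2-ol
Conditions: (R)-selective ketoreductase (NADPH-dependent alcohol dehydrogenase), NADP+ (cat.), i-PrOH (10 vol%), phosphate buffer pH 7.0, 30 °C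
Reagents that add atoms: none
Why: Ketoreductase-catalysed asymmetric carbonyl reduction delivers hydride from NADPH to one enantiotopic face of the methyl ketone (small methyl against large alkenyl group), setting the first stereocentre as the (R)-carbinol and leaving the conjugated C=C intact.

**Step 3**
Reactants: 4 (R,E)-5-((tert-butyldimethylsilyl)oxy)pent-3-en-2-ol
Product: 6 ethyl (R,E)-3-(((tert-butyldimethylsilyl)oxy)methyl)hex-4-enoate, via mixed ketene acetal 5 (not isolated)
Conditions: MeC(OEt)3 (6 equiv), EtCO2H (5 mol%), 140 °C, EtOH distilled off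
Reagents that add atoms: triethyl orthoacetate, CC(OCC)(OCC)OCC
Why: Johnson–Claisen rearrangement through a chair transition state with the carbinol methyl equatorial transfers the C–O chirality suprafacially to the new C–C bond, giving the (R) stereocentre (future C5) and an (E)-propenyl group.

**Step 4**
Reactants: 6 ethyl (R,E)-3-(((tert-butyldimethylsilyl)oxy)methyl)hex-4-enoate
Product: 7 (R,E)-3-(((tert-butyldimethylsilyl)oxy)methyl)-N-methoxy-N-methylhex-4-enamide
Conditions: MeNH(OMe)·HCl (1.5 equiv), i-PrMgCl (3 equiv), THF, −20 to 0 °C; aq. NH4Cl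
Reagents that add atoms: N,O-dimethylhydroxylamine hydrochloride, CNOC.Cl
Why: Weinreb amide formation by aminolysis of the ester with MeN(OMe)MgCl; the stereocentre is β to the carbonyl and cannot epimerise.

**Step 5**
Reactants: 7 (R,E)-3-(((tert-butyldimethylsilyl)oxy)methyl)-N-methoxy-N-methylhex-4-enamide
Product: 8 (R,E)-5-(((tert-butyldimethylsilyl)oxy)methyl)octa-1,6-dien-3-one
Conditions: CH2=CHMgBr (1.5 equiv), THF, 0 °C; cold 1 M HCl quench; used crude
Reagents that add atoms: vinylmagnesium bromide, C=C[Mg]Br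
Why: Weinreb ketone synthesis, in which the chelated tetrahedral adduct stops at mono-addition and releases the vinyl ketone only on acidic quench.

**Step 6**
Reactants: 8 (R,E)-5-(((tert-butyldimethylsilyl)oxy)methyl)octa-1,6-dien-3-one
Product: 9 (R)-4-(((tert-butyldimethylsilyl)oxy)methyl)cyclopent-2-en-1-one
Conditions: second-generation Grubbs catalyst (3 mol%), CH2Cl2 (0.02 M), 40 °C
Reagents that add atoms: none
Why: Ring-closing metathesis between the vinyl ketone and the propenyl group closes the five-membered ring with loss of propene and does not touch the stereocentre.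

**Step 7**
Reactants: 9 (R)-4-(((tert-butyldimethylsilyl)oxy)methyl)cyclopent-2-en-1-one
Product: 11 (4S,5R)-5-allyl-4-(((tert-butyldimethylsilyl)oxy)methyl)cyclopent-2-en-1-one, via lithium dienolate 10 (not isolated)
Conditions: LiN(iPr)2 (1.05 equiv), THF, −78 °C; allyl bromide (1.5 equiv), DMPU, −78 to −30 °C
Reagents that add atoms: allyl bromide, C=CCBr
Why: Kinetic α′-deprotonation and SN2 enolate alkylation place the allyl group trans to the silyloxymethyl arm, although this centre is re-enolised in step 8 so its configuration here does not matter.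

**Step 8**
Reactants: 11 (4S,5R)-5-allyl-4-(((tert-butyldimethylsilyl)oxy)methyl)cyclopent-2-en-1-one
Product: 13 (4S,5S)-5-allyl-4-(((tert-butyldimethylsilyl)oxy)methyl)-5-methylcyclopent-2-en-1-one, via lithium dienolate 12 (not isolated)
Conditions: LiN(iPr)2 (1.1 equiv), THF, −78 °C; MeI (3 equiv), DMPU, −78 to −20 °C
Reagents that add atoms: iodomethane, CI
Why: Enolate alkylation in which MeI approaches the planar enolate anti to the adjacent CH2OTBS group, so the methyl ends trans and the allyl cis to that arm, fixing quaternary C1.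

**Step 9**
Reactants: 13 (4S,5S)-5-allyl-4-(((tert-butyldimethylsilyl)oxy)methyl)-5-methylcyclopent-2-en-1-one
Product: 14 (1S,3S,4S,5S)-3-allyl-4-(((tert-butyldimethylsilyl)oxy)methyl)-3-methyl-6-oxabicyclo[3.1.0]hexan-2-one
Conditions: 30% aq. H2O2, NaOH (0.3 equiv), MeOH, 0 °C; Na2S2O3 wash to remove peroxide
Reagents that add atoms: hydrogen peroxide, OO
Why: Weitz–Scheffer nucleophilic epoxidation attacks only the enone, anti to the neighbouring CH2OTBS group, and the epoxide configuration is erased again in step 11.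

**Step 10**
Reactants: 14 (1S,3S,4S,5S)-3-allyl-4-(((tert-butyldimethylsilyl)oxy)methyl)-3-methyl-6-oxabicyclo[3.1.0]hexan-2-one
Product: 16 (1R,4R,5S)-4-allyl-5-(((tert-butyldimethylsilyl)oxy)methyl)-4-methylcyclopent-2-en-1-ol, via epoxy hydrazone 15 (not isolated)
Conditions: N2H4·H2O (3 equiv), AcOH (0.3 equiv), MeOH, 0 °C to rt
Reagents that add atoms: none
Why: Wharton transposition, in which the epoxy hydrazone fragments with loss of N2, moves the oxygen from C2 to C4 and leaves the C2=C3 alkene, with no α′-hydrogen available for side reactions.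

**Step 11**
Reactants: 16 (1R,4R,5S)-4-allyl-5-(((tert-butyldimethylsilyl)oxy)methyl)-4-methylcyclopent-2-en-1-ol
Product: 17 (4R,5S)-4-allyl-5-(((tert-butyldimethylsilyl)oxy)methyl)-4-methylcyclopent-2-en-1-one
Conditions: Dess–Martin periodinane (1.3 equiv), CH2Cl2, 0 °C to rt
Reagents that add atoms: none
Why: Dess–Martin oxidation of the allylic alcohol gives the transposed enone under non-basic conditions, so the now α-positioned C5–H neither epimerises nor eliminates silanolate.

**Step 12**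
Reactants: 17 (4R,5S)-4-allyl-5-(((tert-butyldimethylsilyl)oxy)methyl)-4-methylcyclopent-2-en-1-one
Product: 18 (2S,3S)-3-allyl-2-(((tert-butyldimethylsilyl)oxy)methyl)-3-methylcyclopentan-1-one
Conditions: Cu(OAc)2·H2O (5 mol%), 1,2-bis(diphenylphosphino)benzene (5 mol%), (EtO)2MeSiH (2 equiv), t-BuOH (2 equiv), toluene, rt
Reagents that add atoms: none
Why: Copper hydride conjugate reduction (Stryker-type 1,4-reduction) saturates only the enone C=C, leaves the isolated allyl group, and protonates at C3 so that C5 is untouched.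

**Step 13**
Reactants: 18 (2S,3S)-3-allyl-2-(((tert-butyldimethylsilyl)oxy)methyl)-3-methylcyclopentan-1-one
Product: 19 (1R,2S,3S)-3-allyl-2-(((tert-butyldimethylsilyl)oxy)methyl)-3-methyl-1-(propan-2-yl)cyclopentan-1-ol
Conditions: anhydrous CeCl3 (2.5 equiv), i-PrMgCl (2.5 equiv), THF, −78 to −20 °C; aq. NH4Cl
Reagents that add atoms: isopropylmagnesium chloride, CC(C)[Mg]Cl
Why: Imamoto organocerium 1,2-addition suppresses enolisation and β-elimination, and i-PrCeCl2 attacks the β face opposite the adjacent CH2OTBS arm and the allyl group, giving the tertiary alcohol with OH cis to the C6 arm.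

**Step 14**
Reactants: 19 (1R,2S,3S)-3-allyl-2-(((tert-butyldimethylsilyl)oxy)methyl)-3-methyl-1-(propan-2-yl)cyclopentan-1-ol
Product: 20 (1R,2S,3S)-3-allyl-2-(hydroxymethyl)-3-methyl-1-(propan-2-yl)cyclopentan-1-ol
Conditions: Bu4NF (1.2 equiv), THF, 0 °C to rt
Reagents that add atoms: none
Why: Fluoride-induced desilylation frees the primary alcohol without affecting the tertiary alcohol or the alkene.

**Step 15**
Reactants: 20 (1R,2S,3S)-3-allyl-2-(hydroxymethyl)-3-methyl-1-(propan-2-yl)cyclopentan-1-ol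
Product: 21 (1R,2S,5R)-2-allyl-5-hydroxy-2-methyl-5-(propan-2-yl)cyclopentane-1-carbaldehyde
Conditions: TEMPO (10 mol%), PhI(OAc)2 (1.1 equiv), CH2Cl2, rt; used crude at once
Reagents that add atoms: none
Why: TEMPO-catalysed oxidation is selective for the primary alcohol and runs without base, so the β-hydroxy aldehyde neither epimerises at C5 nor undergoes retro-aldol cleavage.

**Step 16**
Reactants: 21 (1R,2S,5R)-2-allyl-5-hydroxy-2-methyl-5-(propan-2-yl)cyclopentane-1-carbaldehyde
Product: 22 (1R,2S,3S)-3-allyl-2-(1-hydroxy-3-methylbut-3-en-1-yl)-3-methyl-1-(propan-2-yl)cyclopentan-1-ol (both carbinol epimers)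
Conditions: 2-methylallyl-B(pin) (1.5 equiv), toluene, rt to 40 °C; aq. NaHCO3 work-up
Reagents that add atoms: 2-methylallylboronic acid pinacol ester, CC(=C)CB1OC(C)(C)C(C)(C)O1
Why: Allylboration through a closed six-membered transition state forms the C6–C7 bond under neutral conditions, and both C6 epimers are carried on because this centre is reset in steps 18 and 19.

**Step 17**
Reactants: 22 (1R,2S,3S)-3-allyl-2-(1-hydroxy-3-methylbut-3-en-1-yl)-3-methyl-1-(propan-2-yl)cyclopentan-1-ol (both carbinol epimers)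
Product: 23 (3R,3aS,8aS)-6,8a-dimethyl-3-(propan-2-yl)-1,2,3,3a,4,5,8,8a-octahydroazulene-3,4-diol (both C4 epimers)
Conditions: second-generation Hoveyda–Grubbs catalyst (5 mol%), toluene (0.005 M), 80 °C
Reagents that add atoms: none
Why: Ring-closing metathesis of the cis-disposed allyl and methallyl arms closes the seven-membered ring as the trisubstituted C8=C9 alkene with loss of ethene, and the cis ring fusion follows from the configurations already set at C1 and C5.

**Step 18**
Reactants: 23 (3R,3aS,8aS)-6,8a-dimethyl-3-(propan-2-yl)-1,2,3,3a,4,5,8,8a-octahydroazulene-3,4-diol (both C4 epimers)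
Product: 24 (3R,3aR,8aS)-3-hydroxy-6,8a-dimethyl-3-(propan-2-yl)-2,3,3a,5,8,8a-hexahydroazulen-4(1H)-one
Conditions: Dess–Martin periodinane (1.3 equiv), pyridine (3 equiv), CH2Cl2, 0 °C
Reagents that add atoms: none
Why: Buffered Dess–Martin oxidation converts both epimers into one β-hydroxy ketone without conjugating the β,γ-alkene or triggering retro-aldol cleavage.

**Step 19**
Reactants: 24 (3R,3aR,8aS)-3-hydroxy-6,8a-dimethyl-3-(propan-2-yl)-2,3,3a,5,8,8a-hexahydroazulen-4(1H)-one
Product: 26 (3R,3aS,4R,8aS)-6,8a-dimethyl-3-(propan-2-yl)-1,2,3,3a,4,5,8,8a-octahydroazulene-3,4-diol, via diethylboron chelate 25 (not isolated)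
Conditions: Et2BOMe (1.1 equiv), THF/MeOH 4:1, −78 °C; NaBH4 (1.2 equiv), −78 °C; AcOH, then MeOH co-evaporation
Reagents that add atoms: none
Why: Narasaka–Prasad chelation-controlled reduction holds the C4–O bond syn-coplanar with the C6 carbonyl, so hydride adds from the H5 side, anti to quaternary C1, and gives the 6α-alcohol (syn-1,3-diol).

**Step 20**
Reactants: 26 (3R,3aS,4R,8aS)-6,8a-dimethyl-3-(propan-2-yl)-1,2,3,3a,4,5,8,8a-octahydroazulene-3,4-diol; 27 4-acetoxybenzoyl chloride
Product: 28 (3R,3aS,4R,8aS)-3-hydroxy-6,8a-dimethyl-3-(propan-2-yl)-1,2,3,3a,4,5,8,8a-octahydroazulen-4-yl 4-acetoxybenzoate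
Conditions: Et3N (3 equiv), DMAP (0.2 equiv), CH2Cl2, 0 °C to rt
Reagents that add atoms: none
Why: DMAP-catalysed acylation esterifies the secondary 6-OH only, because the tertiary 4-OH is too hindered to react.

**Step 21**
Reactants: 28 (3R,3aS,4R,8aS)-3-hydroxy-6,8a-dimethyl-3-(propan-2-yl)-1,2,3,3a,4,5,8,8a-octahydroazulen-4-yl 4-acetoxybenzoate
Product: 29 (1S,4R,5S,6R,8R,9S)-8,9-epoxy-4-hydroxydaucan-6-yl 4-acetoxybenzoate (cis-fused; epoxide β)
Conditions: mCPBA (1.2 equiv), NaHCO3 (3 equiv), CH2Cl2, 0 °C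
Reagents that add atoms: m-chloroperoxybenzoic acid, OOC(=O)c1cccc(Cl)c1
Why: Prilezhaev epoxidation is predicted to occur on the convex β face, away from the 6α-aroyloxy group and the cyclopentane ring folded under the α face, giving the epoxide syn to the angular methyl, while the buffer prevents acid-induced opening by the 4-OH.

**Step 22**
Reactants: 29 (1S,4R,5S,6R,8R,9S)-8,9-epoxy-4-hydroxydaucan-6-yl 4-acetoxybenzoate
Product: 30 (1S,4R,5S,6R,8R,9S)-8,9-epoxy-4-hydroxydaucan-6-yl 4-hydroxybenzoate (CNP0163817.4)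
Conditions: K2CO3 (0.2 equiv), MeOH, 0 °C, 20 min; pH 7 buffer quench
Reagents that add atoms: none
Why: Base-catalysed transesterification removes the phenolic acetate far faster than it attacks the hindered secondary benzoate, which is further deactivated once the phenoxide forms, and the epoxide is stable to these conditions.

**Compound list**
1 | 2-((tert-butyldimethylsilyl)oxy)acetaldehyde | CC(C)(C)[Si](C)(C)OCC=O | starting material
2 | 1-(triphenyl-λ5-phosphanylidene)propan-2-one | CC(=O)C=P(c1ccccc1)(c1ccccc1)c1ccccc1 | starting material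
3 | (E)-5-((tert-butyldimethylsilyl)oxy)pent-3-en-2-one | CC(=O)/C=C/CO[Si](C)(C)C(C)(C)C | intermediate
4 | (R,E)-5-((tert-butyldimethylsilyl)oxy)pent-3-en-2-ol | C[C@@H](O)/C=C/CO[Si](C)(C)C(C)(C)C | intermediate
5 | (R,E)-tert-butyl((4-((1-ethoxyvinyl)oxy)pent-2-en-1-yl)oxy)dimethylsilane (mixed ketene acetal, not isolated) | C=C(OCC)O[C@H](C)/C=C/CO[Si](C)(C)C(C)(C)C | intermediate
6 | ethyl (R,E)-3-(((tert-butyldimethylsilyl)oxy)methyl)hex-4-enoate | CCOC(=O)C[C@@H](CO[Si](C)(C)C(C)(C)C)/C=C/C | intermediate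
7 | (R,E)-3-(((tert-butyldimethylsilyl)oxy)methyl)-N-methoxy-N-methylhex-4-enamide | CON(C)C(=O)C[C@@H](CO[Si](C)(C)C(C)(C)C)/C=C/C | intermediate
8 | (R,E)-5-(((tert-butyldimethylsilyl)oxy)methyl)octa-1,6-dien-3-one | C=CC(=O)C[C@@H](CO[Si](C)(C)C(C)(C)C)/C=C/C | intermediate
9 | (R)-4-(((tert-butyldimethylsilyl)oxy)methyl)cyclopent-2-en-1-one | O=C1C=C[C@H](CO[Si](C)(C)C(C)(C)C)C1 | intermediate
10 | lithium (S)-3-(((tert-butyldimethylsilyl)oxy)methyl)cyclopenta-1,4-dien-1-olate (α′-dienolate of 9, not isolated) | [Li]OC1=C[C@@H](CO[Si](C)(C)C(C)(C)C)C=C1 | intermediate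
11 | (4S,5R)-5-allyl-4-(((tert-butyldimethylsilyl)oxy)methyl)cyclopent-2-en-1-one | O=C1C=C[C@H](CO[Si](C)(C)C(C)(C)C)[C@H]1CC=C | intermediate
12 | lithium (S)-2-allyl-3-(((tert-butyldimethylsilyl)oxy)methyl)cyclopenta-1,4-dien-1-olate (α′-dienolate of 11, not isolated) | [Li]OC1=C(CC=C)[C@@H](CO[Si](C)(C)C(C)(C)C)C=C1 | intermediate
13 | (4S,5S)-5-allyl-4-(((tert-butyldimethylsilyl)oxy)methyl)-5-methylcyclopent-2-en-1-one | O=C1C=C[C@H](CO[Si](C)(C)C(C)(C)C)[C@]1(C)CC=C | intermediate
14 | (1S,3S,4S,5S)-3-allyl-4-(((tert-butyldimethylsilyl)oxy)methyl)-3-methyl-6-oxabicyclo[3.1.0]hexan-2-one | O=C1[C@H]2O[C@H]2[C@H](CO[Si](C)(C)C(C)(C)C)[C@]1(C)CC=C | intermediate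
15 | hydrazone of 14 at the ring carbonyl (not isolated) | NN=C1[C@H]2O[C@H]2[C@H](CO[Si](C)(C)C(C)(C)C)[C@]1(C)CC=C | intermediate
16 | (1R,4R,5S)-4-allyl-5-(((tert-butyldimethylsilyl)oxy)methyl)-4-methylcyclopent-2-en-1-ol | O[C@@H]1C=C[C@@](C)(CC=C)[C@H]1CO[Si](C)(C)C(C)(C)C | intermediate
17 | (4R,5S)-4-allyl-5-(((tert-butyldimethylsilyl)oxy)methyl)-4-methylcyclopent-2-en-1-one | O=C1C=C[C@@](C)(CC=C)[C@H]1CO[Si](C)(C)C(C)(C)C | intermediate
18 | (2S,3S)-3-allyl-2-(((tert-butyldimethylsilyl)oxy)methyl)-3-methylcyclopentan-1-one | O=C1CC[C@@](C)(CC=C)[C@H]1CO[Si](C)(C)C(C)(C)C | intermediate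
19 | (1R,2S,3S)-3-allyl-2-(((tert-butyldimethylsilyl)oxy)methyl)-3-methyl-1-(propan-2-yl)cyclopentan-1-ol | CC(C)[C@]1(O)CC[C@@](C)(CC=C)[C@H]1CO[Si](C)(C)C(C)(C)C | intermediate
20 | (1R,2S,3S)-3-allyl-2-(hydroxymethyl)-3-methyl-1-(propan-2-yl)cyclopentan-1-ol | CC(C)[C@]1(O)CC[C@@](C)(CC=C)[C@H]1CO | intermediate
21 | (1R,2S,5R)-2-allyl-5-hydroxy-2-methyl-5-(propan-2-yl)cyclopentane-1-carbaldehyde | CC(C)[C@]1(O)CC[C@@](C)(CC=C)[C@H]1C=O | intermediate
22 | (1R,2S,3S)-3-allyl-2-(1-hydroxy-3-methylbut-3-en-1-yl)-3-methyl-1-(propan-2-yl)cyclopentan-1-ol (both carbinol epimers) | CC(C)[C@]1(O)CC[C@@](C)(CC=C)[C@H]1C(O)CC(C)=C | intermediate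
23 | (3R,3aS,8aS)-6,8a-dimethyl-3-(propan-2-yl)-1,2,3,3a,4,5,8,8a-octahydroazulene-3,4-diol (both C4 epimers) | CC(C)[C@]1(O)CC[C@@]2(C)CC=C(C)CC(O)[C@H]21 | intermediate
24 | (3R,3aR,8aS)-3-hydroxy-6,8a-dimethyl-3-(propan-2-yl)-2,3,3a,5,8,8a-hexahydroazulen-4(1H)-one | CC(C)[C@]1(O)CC[C@@]2(C)CC=C(C)CC(=O)[C@H]21 | intermediate
25 | O-diethylboryl derivative of 24 at the tertiary oxygen, chelated to the ring carbonyl (not isolated) | CC(C)[C@]1(OB(CC)CC)CC[C@@]2(C)CC=C(C)CC(=O)[C@H]21 | intermediate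
26 | (3R,3aS,4R,8aS)-6,8a-dimethyl-3-(propan-2-yl)-1,2,3,3a,4,5,8,8a-octahydroazulene-3,4-diol | CC(C)[C@]1(O)CC[C@@]2(C)CC=C(C)C[C@@H](O)[C@H]21 | intermediate
27 | 4-acetoxybenzoyl chloride | CC(=O)Oc1ccc(cc1)C(Cl)=O | starting material
28 | (3R,3aS,4R,8aS)-3-hydroxy-6,8a-dimethyl-3-(propan-2-yl)-1,2,3,3a,4,5,8,8a-octahydroazulen-4-yl 4-acetoxybenzoate | CC(C)[C@]1(O)CC[C@@]2(C)CC=C(C)C[C@@H](OC(=O)c3ccc(OC(C)=O)cc3)[C@H]21 | intermediate
29 | (1S,4R,5S,6R,8R,9S)-8,9-epoxy-4-hydroxydaucan-6-yl 4-acetoxybenzoate | CC(C)[C@]1(O)CC[C@@]2(C)C[C@@H]3O[C@]3(C)C[C@@H](OC(=O)c3ccc(OC(C)=O)cc3)[C@H]21 | intermediate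
30 | (1S,4R,5S,6R,8R,9S)-8,9-epoxy-4-hydroxydaucan-6-yl 4-hydroxybenzoate | CC(C)[C@]1(O)CC[C@@]2(C)C[C@@H]3O[C@]3(C)C[C@@H](OC(=O)c3ccc(O)cc3)[C@H]21 | target

**Totals**
Total step count: 22. Longest linear sequence: 22 steps (1 to 30); 27 is a purchased fragment.

**Three steps most likely to fail, with fallbacks**

Step 8 (with step 7). The cross-conjugated dienolates 10 and 12 are cyclopentadienyl-type species. They can lose the γ-hydrogen at C5, undergo 1,5-hydrogen shifts or add to unreacted enone, and the quaternisation needs high anti selectivity. The fallback sets out from 9 and comes back at 14. Compound 9 is epoxidised first (30% H2O2, NaOH, MeOH, 0 °C) to the epoxy ketone (1S,4S,5S)-4-(((tert-butyldimethylsilyl)oxy)methyl)-6-oxabicyclo[3.1.0]hexan-2-one F1. Its ordinary ketone enolate (LiN(iPr)2, THF, −78 °C) no longer has a vinylogous C5–H. It is allylated to (1S,3R,4S,5S)-3-allyl-4-(((tert-butyldimethylsilyl)oxy)methyl)-6-oxabicyclo[3.1.0]hexan-2-one F2. A second deprotonation and MeI, again anti to the silyloxymethyl arm, gives 14 directly. Compounds 11 to 13 are bypassed.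

Step 10. Wharton reactions of hindered cyclopentanone epoxides can be low-yielding because hydrazone formation next to the quaternary carbon is slow. The fallback sets out from 14 and comes back at 16. Reduction (NaBH4, CeCl3·7H2O, MeOH, −20 °C) gives the epoxy alcohol 3-allyl-4-(((tert-butyldimethylsilyl)oxy)methyl)-3-methyl-6-oxabicyclo[3.1.0]hexan-2-ol F3 (either carbinol epimer). This is converted (NaH, CS2, then MeI, THF) into the xanthate O-[3-allyl-4-(((tert-butyldimethylsilyl)oxy)methyl)-3-methyl-6-oxabicyclo[3.1.0]hexan-2-yl] S-methyl carbonodithioate F4. Bu3SnH and AIBN in toluene at 90 °C then generate the C2 radical, which opens the adjacent epoxide. The resulting C4 alkoxy radical is reduced to 16. This radical deoxygenation–fragmentation replaces the ionic hydrazone chemistry.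

Step 21. The β-face preference of the peracid is a prediction from the shape of the cis-fused bicycle, not a precedent, and the α-epoxide could dominate. The fallback sets out from 28 and comes back at 30. If electrophiles prefer the α face, 28 is treated with NBS in THF/H2O at 0 °C. The bromonium ion forms on the α face and water opens it at tertiary C8 from the β face, giving the bromohydrin (1S,4R,5S,6R,8R,9R)-9-bromo-4,8-dihydroxydaucan-6-yl 4-acetoxybenzoate F5. K2CO3 in MeOH then closes the 8β,9β-epoxide by backside displacement of bromide and removes the phenolic acetate in the same flask, giving 30 without passing through 29.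

**Further compounds**
F1 | step 8 | (1S,4S,5S)-4-(((tert-butyldimethylsilyl)oxy)methyl)-6-oxabicyclo[3.1.0]hexan-2-one | O=C1[C@H]2O[C@H]2[C@H](CO[Si](C)(C)C(C)(C)C)C1
F2 | step 8 | (1S,3R,4S,5S)-3-allyl-4-(((tert-butyldimethylsilyl)oxy)methyl)-6-oxabicyclo[3.1.0]hexan-2-one | O=C1[C@H]2O[C@H]2[C@H](CO[Si](C)(C)C(C)(C)C)[C@H]1CC=C
F3 | step 10 | 3-allyl-4-(((tert-butyldimethylsilyl)oxy)methyl)-3-methyl-6-oxabicyclo[3.1.0]hexan-2-ol (ring configuration as in 14; either carbinol epimer) | OC1[C@H]2O[C@H]2[C@H](CO[Si](C)(C)C(C)(C)C)[C@]1(C)CC=C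
F4 | step 10 | O-[3-allyl-4-(((tert-butyldimethylsilyl)oxy)methyl)-3-methyl-6-oxabicyclo[3.1.0]hexan-2-yl] S-methyl carbonodithioate | CSC(=S)OC1[C@H]2O[C@H]2[C@H](CO[Si](C)(C)C(C)(C)C)[C@]1(C)CC=C
F5 | step 21 | (1S,4R,5S,6R,8R,9R)-9-bromo-4,8-dihydroxydaucan-6-yl 4-acetoxybenzoate | CC(C)[C@]1(O)CC[C@@]2(C)C[C@@H](Br)[C@](C)(O)C[C@@H](OC(=O)c3ccc(OC(C)=O)cc3)[C@H]21
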